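**Retrosynthetic overview**

Numbering (cembrane): carbocycle C1–C14; C15 = CMe2 on C1, tied through O to C3 (oxolane ring C1–C2–C3–O–C15); C18 = CH2O on C4; C19 = formyl carbon on C8; C20 = CH3 on C12.
Feature used: in the 14-membered ring, one extra bond C19–C12 would fold C8, C9, C10, C11, C12 and C19 into a cyclohexane with oxygen on C19 and on C11, both attached to C12. The C19=O and Z-C11=C12 π bonds are therefore the two halves of one Grob fragmentation.
Disconnections: malonic half ester ⇒ C18 alcohol + Meldrum's acid; 14-ring ⇒ oxolane-fused bicyclo[9.3.1]pentadecene 19-hydroxy-11-mesylate (C12–C19 cleavage); 12-ring ⇒ intramolecular HWE at C7=C8; quaternary C12 ⇒ cyclohexane-1,3-dione + C13 aldehyde + MeI, then desymmetrising reduction; C3–C4 ⇒ Evans syn aldol on the keto aldehyde from (R)-limonene (source of C1).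
Ring order: oxolane (step 5), six-membered ring brought in ready-made (step 11), 12-membered ring (step 18), 14-membered ring released by merging the two (step 22).

Key step: step 22

Assumption: the ketoreductase of step 13 is picked from a commercial panel by screening for the (11R,12R)-cis ketol. C11, C12 and C19 are erased in step 22, so only their all-cis relative arrangement bears on the target. The spatial arrangement at C1, C3 and C4 never changes after step 4, although CIP letters do.

**Route**

Step 1
Reactants: 1 (R)-limonene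
Product: 3 (3R)-3-isopropenyl-6-oxoheptanal, via secondary ozonide 2 (not isolated)
Conditions: O3 (1.0 equiv, metered), CH2Cl2, −78 °C; PPh3, −78 °C → rt
Reagents that add atoms: ozone, [O-][O+]=O
Why: Chemoselective ozonolysis with reductive work-up, in which the electron-rich trisubstituted ring alkene takes up the single equivalent of ozone ahead of the 1,1-disubstituted isopropenyl group and the stereocentre (future C1) is untouched.

Step 2
Reactants: 4 δ-valerolactone
Product: 6 5-(benzyloxy)pentanoic acid, via potassium 5-hydroxypentanoate 5 (not isolated)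
Conditions: KOH (powder, excess), BnBr, toluene, reflux; H2O extraction, then HCl to pH 2
Reagents that add atoms: potassium hydroxide, [K+].[OH-]; benzyl bromide, BrCc1ccccc1
Why: Lactone saponification followed in the same pot by Williamson etherification of the liberated alkoxide, any benzyl ester being re-saponified by the excess KOH.

Step 3
Reactants: 6 5-(benzyloxy)pentanoic acid; 7 (S)-4-benzyloxazolidin-2-one
Product: 9 (S)-4-benzyl-3-[5-(benzyloxy)pentanoyl]oxazolidin-2-one, via mixed pivalic anhydride 8 (not isolated)
Conditions: PivCl, Et3N, THF, −20 °C; then 7, LiCl, −20 °C → rt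
Reagents that add atoms: none
Why: N-acylation of the oxazolidinone through a mixed anhydride, the bulky pivaloyl carbonyl steering attack to the pentanoyl carbonyl.

Step 4
Reactants: 9 (S)-4-benzyl-3-[5-(benzyloxy)pentanoyl]oxazolidin-2-one; 3 (3R)-3-isopropenyl-6-oxoheptanal
Product: 11 (S)-4-benzyl-3-[(2S,3R,5R)-2-(3-benzyloxypropyl)-3-hydroxy-5-isopropenyl-8-oxononanoyl]oxazolidin-2-one, via Z-boron enolate 10 (not isolated)
Conditions: Bu2BOTf, Et3N, CH2Cl2, −78 → 0 °C; 3, −78 → 0 °C; pH 7 buffer, MeOH, H2O2, 0 °C
Reagents that add atoms: none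
Why: Evans syn aldol in which the Z-boron enolate reacts through a Zimmerman–Traxler chair on the face away from the auxiliary benzyl group, setting C4 and C3 together (syn, 4S/3R in the imide), while the aldehyde far outruns the methyl ketone as electrophile.

Step 5
Reactants: 11 aldol adduct
Product: 12 (S)-4-benzyl-3-{(2S)-5-benzyloxy-2-[(2R,4R)-5,5-dimethyl-4-(3-oxobutyl)oxolan-2-yl]pentanoyl}oxazolidin-2-one
Conditions: [N,N′-bis(3,5-di-tert-butylsalicylidene)-1,2-cyclohexanediaminato]cobalt (C36H52CoN2O2, divalent cobalt, 3 mol %), N-fluoro-2,4,6-trimethylpyridinium triflate, (Me2SiH)2O, PhCF3, rt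
Reagents that add atoms: none
Why: Cobalt-hydride hydrogen-atom-transfer hydroalkoxylation (Mukaiyama-type, radical–polar crossover) puts H on the CH2 terminus of the isopropenyl group and lets the C3 hydroxyl capture the oxidised tertiary C15 centre 5-exo, so no new stereocentre arises, the cis relation of C4 and C14 follows from C1 and C3, and neither C1–H scrambling nor ketone activation by Brønsted acid is risked.

Step 6
Reactants: 12 oxolane methyl ketone
Product: 13 (S)-3-{(2S)-2-[(2R,4R)-4-(2-acetoxyethyl)-5,5-dimethyloxolan-2-yl]-5-benzyloxypentanoyl}-4-benzyloxazolidin-2-one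
Conditions: mCPBA, CF3CO2H (cat.), CH2Cl2, 0 °C → rt, dark
Reagents that add atoms: mCPBA, O=C(OO)c1cccc(Cl)c1
Why: Baeyer–Villiger oxidation in which the primary C13 methylene migrates in preference to methyl, turning the two surplus limonene carbons into an acetate at a stage where the alkene is gone and no silyl ether is yet present.

Step 7
Reactants: 13 imide acetate
Product: 14 2-{(3R,5R)-5-[(2R)-5-benzyloxy-1-hydroxypentan-2-yl]-2,2-dimethyloxolan-3-yl}ethyl acetate
Conditions: NaBH4, THF/H2O (4:1), 0 °C → rt
Reagents that add atoms: none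
Why: Reductive auxiliary removal with aqueous borohydride reduces the activated imide carbonyl to the C18 alcohol while a plain acetate is inert to NaBH4, so the two primary oxygen termini stay differentiated and C4 is not epimerised because the transient aldehyde is reduced at once.

Step 8
Reactants: 14 C18 alcohol
Product: 15 2-{(3R,5R)-5-[(2R)-5-benzyloxy-1-(tert-butyldimethylsilyloxy)pentan-2-yl]-2,2-dimethyloxolan-3-yl}ethyl acetate
Conditions: TBSCl, imidazole, DMF, 0 °C → rt
Reagents that add atoms: tert-butyldimethylsilyl chloride, CC(C)(C)[Si](C)(C)Cl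
Why: Standard silylation of the only free hydroxyl group.

Step 9
Reactants: 15 silyl ether acetate
Product: 16 2-{(3R,5R)-5-[(2R)-5-benzyloxy-1-(tert-butyldimethylsilyloxy)pentan-2-yl]-2,2-dimethyloxolan-3-yl}ethanol
Conditions: K2CO3 (cat.), MeOH, 0 °C → rt
Reagents that add atoms: none
Why: Base-catalysed transesterification removes the acetate without affecting silyl or benzyl ethers.

Step 10
Reactants: 16 C13 alcohol
Product: 17 2-{(3S,5R)-5-[(2R)-5-benzyloxy-1-(tert-butyldimethylsilyloxy)pentan-2-yl]-2,2-dimethyloxolan-3-yl}acetaldehyde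
Conditions: DMP, CH2Cl2, 0 °C → rt
Reagents that add atoms: none
Why: Dess–Martin oxidation to the C13 aldehyde, whose α-carbon C14 is a CH2, so no centre can epimerise (the CIP letter at C1 changes by priority only).

Step 11
Reactants: 17 C13 aldehyde; 18 cyclohexane-1,3-dione
Product: 20 2-{2-[(3R,5R)-5-((2R)-5-benzyloxy-1-(tert-butyldimethylsilyloxy)pentan-2-yl)-2,2-dimethyloxolan-3-yl]ethyl}cyclohexane-1,3-dione, via alkylidene dione 19 (not isolated)
Conditions: L-proline (20 mol %), diethyl 2,6-dimethyl-1,4-dihydropyridine-3,5-dicarboxylate (Hantzsch ester), CH2Cl2, rt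
Reagents that add atoms: none
Why: Organocatalytic three-component reductive alkylation, in which Knoevenagel condensation gives 19 and conjugate hydride transfer from the Hantzsch ester reduces it before a second dione can add, forming C12–C13.

Step 12
Reactants: 20 2-alkyl dione
Product: 21 2-methyl-2-{2-[(3R,5R)-5-((2R)-5-benzyloxy-1-(tert-butyldimethylsilyloxy)pentan-2-yl)-2,2-dimethyloxolan-3-yl]ethyl}cyclohexane-1,3-dione
Conditions: MeI, K2CO3, acetone, 50 °C
Reagents that add atoms: iodomethane, CI
Why: C-alkylation of the stabilised 1,3-dione enolate with the soft electrophile MeI installs C20 and makes C12 quaternary but still prochiral.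

Step 13
Reactants: 21 2,2-disubstituted dione
Product: 22 (2R,3R)-3-hydroxy-2-methyl-2-{2-[(3R,5R)-5-((2R)-5-benzyloxy-1-(tert-butyldimethylsilyloxy)pentan-2-yl)-2,2-dimethyloxolan-3-yl]ethyl}cyclohexan-1-one
Conditions: anti-Prelog NADPH-dependent ketoreductase (Lactobacillus kefir alcohol dehydrogenase type, panel-selected), NADP+ (cat.), iPrOH, DMSO, potassium phosphate buffer pH 7, MgSO4, 30 °C
Reagents that add atoms: none
Why: Enzymatic desymmetrising mono-reduction of a 2,2-disubstituted cyclic 1,3-dione, the active site delivering hydride to one face of one of the two diastereotopic carbonyls and thereby fixing C11 (R) and C12 (R) together with the hydroxyl cis to the C13 chain.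

Step 14
Reactants: 22 ketol
Product: 23 C11 triethylsilyl ether of 22
Conditions: TESOTf, 2,6-lutidine, CH2Cl2, −78 → 0 °C
Reagents that add atoms: triethylsilyl triflate, CC[Si](CC)(CC)OS(=O)(=O)C(F)(F)F
Why: Silylation of the hindered carbinol blocks retro-aldol cleavage of the C11–C12 bond in the basic steps that follow, with a group markedly more acid-labile than the primary TBS ether.

Step 15
Reactants: 23 silylated ketone
Product: 26 C8 diethyl phosphonate of 23 (C8 epimers), via lithium enolate 24 (not isolated), via keto phosphonite 25 (not isolated)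
Conditions: LDA, THF, −78 °C; ClP(OEt)2, −78 °C → rt; H2O2 (30 % aq.), 0 °C
Reagents that add atoms: diethyl chlorophosphite, CCOP(Cl)OCC; hydrogen peroxide, OO
Why: Enolisation is possible only at C8 because C12 is quaternary, the soft trivalent-phosphorus chloride is attacked by the enolate carbon (C-phosphinylation, where a chlorophosphate would react at oxygen), and peroxide oxidation gives the β-keto phosphonate, whose C8 configuration is irrelevant because C8 becomes sp2.

Step 16
Reactants: 26 keto phosphonate benzyl ether
Product: 27 keto phosphonate with free C7 hydroxyl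
Conditions: H2 (1 atm), Pd/C, EtOAc, rt
Reagents that add atoms: none
Why: Benzyl ether hydrogenolysis, clean here because the molecule holds no alkene and neutral EtOAc spares both silyl ethers.

Step 17
Reactants: 27 C7 alcohol
Product: 28 keto phosphonate C7 aldehyde
Conditions: DMP, CH2Cl2, 0 °C → rt
Reagents that add atoms: none
Why: Dess–Martin oxidation of the only free alcohol under non-basic conditions, so the phosphonate does not react prematurely.

Step 18
Reactants: 28 keto phosphonate aldehyde
Product: 29 oxolane-fused (7E)-bicyclo[9.3.1]pentadecenone with C19 ketone bridging C8 and C12 plus 11-OTES and 18-OTBS (1R,3R,4R,11R,12R)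
Conditions: LiCl, DBU, MeCN (ca. 1 mM, slow addition of 28), rt
Reagents that add atoms: none
Why: Intramolecular Horner–Wadsworth–Emmons olefination under soft-enolisation conditions and high dilution closes the 12-membered ring at C7=C8 and should favour the E-alkylidene ketone (C6 trans to C19, trans within the 12-ring), which is the geometry needed for C6 cis to C9 in the target.

Step 19
Reactants: 29 bridged enone TES ether
Product: 30 bridged enone with free C11 hydroxyl
Conditions: PPTS (cat.), MeOH/CH2Cl2, 0 °C → rt
Reagents that add atoms: none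
Why: Acid-catalysed methanolysis exploits the much higher lability of triethylsilyl over tert-butyldimethylsilyl ethers, and any C18 hydroxyl set free by over-reaction could be re-silylated selectively as the only primary alcohol.

Step 20
Reactants: 30 hydroxy enone
Product: 31 bridged enone C11 mesylate
Conditions: MsCl, Et3N, CH2Cl2, 0 °C
Reagents that add atoms: methanesulfonyl chloride, CS(=O)(=O)Cl
Why: Mesylation through sulfene copes with the neopentyl-type secondary alcohol and retains the C11 configuration because only the O–H bond is touched.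

Step 21
Reactants: 31 enone mesylate
Product: 32 oxolane-fused bicyclo[9.3.1]pentadecene 19-hydroxy-11-mesylate (1R,3R,4R,7E,11R,12S,19S; C13 branch and OMs and OH all on one face of the cyclohexane)
Conditions: NaBH4, CeCl3·7H2O, MeOH, −78 °C
Reagents that add atoms: none
Why: Luche 1,2-reduction in which hydride enters C19 axially from the face opposite the axial C13 branch and the nine-atom bridge, placing the hydroxyl equatorial and cis to the mesylate, while the protic medium at low temperature protonates the alkoxide before it can fragment.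

Step 22
Reactants: 32 hydroxy mesylate
Product: 34 (1R,3R,4R,7E,11Z)-18-(tert-butyldimethylsilyloxy)-3,15-epoxycembra-7,11-dien-19-al, via potassium alkoxide 33 (not isolated)
Conditions: KOtBu (1.1 equiv), THF, 0 °C
Reagents that add atoms: none
Why: KOtBu deprotonates the C19 carbinol, and alkoxide 33 collapses to C19=O while the C12–C19 σ electrons flow into the σ* orbital of the antiperiplanar C11–OMs bond, so mesylate leaves and C11=C12 forms in one concerted Grob fragmentation of a cyclic 1,3-diol monosulfonate, a reaction type well established for ring expansion of fused and bridged bicycles. No ring closes by bond formation: cutting out the one-carbon bridge C19 merges the six- and twelve-membered rings, and the 14-membered carbocycle is the former periphery of the bicycle. No stereocentre is created (C11, C12 and C19 vanish); the only stereochemical output is alkene geometry, and it is stereospecific, since with the mesylate equatorial the cis C13 branch on C12 is axial and gauche to C10, so C10 and C13 end up cis (Z) and C20 trans to C10. The C7=C8 geometry is carried over and appears as the E-enal with C6 cis to C9. The step needs fragmentation to beat oxetane closure, E2 loss of mesylate and base damage to the enal: the cis hydroxy mesylate cannot reach the backside of C11, quaternary C12 has no hydrogen, the equatorial mesylate has no antiperiplanar hydrogen on C10, and near-stoichiometric base at 0 °C limits enolisation of 34.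

Step 23
Reactants: 34 macrocyclic dienal silyl ether
Product: 35 (1R,3R,4R,7E,11Z)-18-hydroxy-3,15-epoxycembra-7,11-dien-19-al
Conditions: HF·pyridine, THF, 0 °C → rt
Reagents that add atoms: none
Why: Fluoride desilylation in a mildly acidic medium avoids the basic conditions that could enolise or deconjugate the enal.

Step 24
Reactants: 35 C18 alcohol; 36 Meldrum's acid
Product: 37 3-{[(1R,3R,4R,7E,11Z)-3,15-epoxy-19-oxocembra-7,11-dien-18-yl]oxy}-3-oxopropanoic acid
Conditions: toluene, 95 °C
Reagents that add atoms: none
Why: Thermal acylation by Meldrum's acid, the alcohol opening the dioxanedione with loss of acetone to give the malonic half ester directly, under neutral conditions and below the decarboxylation temperature.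

**Compound list**

1 | (R)-limonene | CC1=CC[C@@H](CC1)C(C)=C | starting material
2 | limonene ring-alkene secondary ozonide (1,2,4-trioxolane, isopropenyl intact) | CC12CC[C@H](CC(OO1)O2)C(C)=C | intermediate
3 | (3R)-3-isopropenyl-6-oxoheptanal | O=CC[C@@H](CCC(C)=O)C(C)=C | intermediate
4 | δ-valerolactone | O=C1CCCCO1 | starting material
5 | potassium 5-hydroxypentanoate | [K+].[O-]C(=O)CCCCO | intermediate
6 | 5-(benzyloxy)pentanoic acid | O=C(O)CCCCOCc1ccccc1 | intermediate
7 | (S)-4-benzyloxazolidin-2-one | O=C1N[C@@H](Cc2ccccc2)CO1 | starting material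
8 | 5-(benzyloxy)pentanoic pivalic anhydride | CC(C)(C)C(=O)OC(=O)CCCCOCc1ccccc1 | intermediate
9 | (S)-4-benzyl-3-[5-(benzyloxy)pentanoyl]oxazolidin-2-one | O=C(CCCCOCc1ccccc1)N1C(=O)OC[C@@H]1Cc1ccccc1 | intermediate
10 | (Z)-dibutylboron enolate of 9 | CCCCB(CCCC)O/C(=C\CCCOCc1ccccc1)N1C(=O)OC[C@@H]1Cc1ccccc1 | intermediate
11 | syn aldol adduct (imide, C3–OH, isopropenyl, methyl ketone) | CC(=O)CC[C@H](C[C@@H](O)[C@H](CCCOCc1ccccc1)C(=O)N1C(=O)OC[C@@H]1Cc1ccccc1)C(C)=C | intermediate
12 | oxolane imide methyl ketone | CC(=O)CC[C@@H]2C[C@@H](OC2(C)C)[C@H](CCCOCc1ccccc1)C(=O)N1C(=O)OC[C@@H]1Cc1ccccc1 | intermediate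
13 | oxolane imide C13 acetate | CC(=O)OCC[C@@H]2C[C@@H](OC2(C)C)[C@H](CCCOCc1ccccc1)C(=O)N1C(=O)OC[C@@H]1Cc1ccccc1 | intermediate
14 | C18 alcohol C13 acetate | CC(=O)OCC[C@@H]1C[C@@H](OC1(C)C)[C@H](CCCOCc1ccccc1)CO | intermediate
15 | C18 TBS ether C13 acetate | CC(=O)OCC[C@@H]1C[C@@H](OC1(C)C)[C@H](CCCOCc1ccccc1)CO[Si](C)(C)C(C)(C)C | intermediate
16 | C13 alcohol | OCC[C@@H]1C[C@@H](OC1(C)C)[C@H](CCCOCc1ccccc1)CO[Si](C)(C)C(C)(C)C | intermediate
17 | C13 aldehyde | O=CC[C@@H]1C[C@@H](OC1(C)C)[C@H](CCCOCc1ccccc1)CO[Si](C)(C)C(C)(C)C | intermediate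
18 | cyclohexane-1,3-dione | O=C1CCCC(=O)C1 | starting material
19 | 2-alkylidene cyclohexane-1,3-dione (C12=C13) | O=C1CCCC(=O)C1=CC[C@@H]1C[C@@H](OC1(C)C)[C@H](CCCOCc1ccccc1)CO[Si](C)(C)C(C)(C)C | intermediate
20 | 2-alkyl cyclohexane-1,3-dione | O=C1CCCC(=O)C1CC[C@@H]1C[C@@H](OC1(C)C)[C@H](CCCOCc1ccccc1)CO[Si](C)(C)C(C)(C)C | intermediate
21 | 2-alkyl-2-methyl cyclohexane-1,3-dione | CC1(CC[C@@H]2C[C@@H](OC2(C)C)[C@H](CCCOCc2ccccc2)CO[Si](C)(C)C(C)(C)C)C(=O)CCCC1=O | intermediate
22 | (11R,12R)-ketol, OH cis to C13 chain | C[C@]1(CC[C@@H]2C[C@@H](OC2(C)C)[C@H](CCCOCc2ccccc2)CO[Si](C)(C)C(C)(C)C)C(=O)CCC[C@H]1O | intermediate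
23 | C11 TES ether of 22 | C[C@]1(CC[C@@H]2C[C@@H](OC2(C)C)[C@H](CCCOCc2ccccc2)CO[Si](C)(C)C(C)(C)C)C(=O)CCC[C@H]1O[Si](CC)(CC)CC | intermediate
24 | lithium C8=C19 enolate of 23 | [Li+].C[C@]1(CC[C@@H]2C[C@@H](OC2(C)C)[C@H](CCCOCc2ccccc2)CO[Si](C)(C)C(C)(C)C)C([O-])=CCC[C@H]1O[Si](CC)(CC)CC | intermediate
25 | C8 diethyl phosphonite (trivalent phosphorus) | C[C@]1(CC[C@@H]2C[C@@H](OC2(C)C)[C@H](CCCOCc2ccccc2)CO[Si](C)(C)C(C)(C)C)C(=O)C(P(OCC)OCC)CC[C@H]1O[Si](CC)(CC)CC | intermediate
26 | C8 diethyl phosphonate, C7 benzyl ether | C[C@]1(CC[C@@H]2C[C@@H](OC2(C)C)[C@H](CCCOCc2ccccc2)CO[Si](C)(C)C(C)(C)C)C(=O)C(P(=O)(OCC)OCC)CC[C@H]1O[Si](CC)(CC)CC | intermediate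
27 | C8 diethyl phosphonate, C7 alcohol | C[C@]1(CC[C@@H]2C[C@@H](OC2(C)C)[C@H](CCCO)CO[Si](C)(C)C(C)(C)C)C(=O)C(P(=O)(OCC)OCC)CC[C@H]1O[Si](CC)(CC)CC | intermediate
28 | C8 diethyl phosphonate, C7 aldehyde | C[C@]1(CC[C@@H]2C[C@@H](OC2(C)C)[C@H](CCC=O)CO[Si](C)(C)C(C)(C)C)C(=O)C(P(=O)(OCC)OCC)CC[C@H]1O[Si](CC)(CC)CC | intermediate
29 | bridged (7E)-enone, 11-OTES, 18-OTBS | C[C@@]12CC[C@@H]3C[C@@H](OC3(C)C)[C@@H](CO[Si](C)(C)C(C)(C)C)CC/C=C(\CC[C@H]1O[Si](CC)(CC)CC)C2=O | intermediate
30 | bridged (7E)-enone, 11-OH | C[C@@]12CC[C@@H]3C[C@@H](OC3(C)C)[C@@H](CO[Si](C)(C)C(C)(C)C)CC/C=C(\CC[C@H]1O)C2=O | intermediate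
31 | bridged (7E)-enone, 11-OMs | C[C@@]12CC[C@@H]3C[C@@H](OC3(C)C)[C@@H](CO[Si](C)(C)C(C)(C)C)CC/C=C(\CC[C@H]1OS(C)(=O)=O)C2=O | intermediate
32 | bridged all-cis 19-hydroxy-11-mesylate (fragmentation precursor) | C[C@@]12CC[C@@H]3C[C@@H](OC3(C)C)[C@@H](CO[Si](C)(C)C(C)(C)C)CC/C=C(\CC[C@H]1OS(C)(=O)=O)[C@@H]2O | intermediate
33 | potassium C19 alkoxide of 32 | [K+].C[C@@]12CC[C@@H]3C[C@@H](OC3(C)C)[C@@H](CO[Si](C)(C)C(C)(C)C)CC/C=C(\CC[C@H]1OS(C)(=O)=O)[C@@H]2[O-] | intermediate
34 | macrocyclic (7E,11Z)-dienal, 18-OTBS | C/C1=C/CC/C(C=O)=C\CC[C@H](CO[Si](C)(C)C(C)(C)C)[C@H]2C[C@@H](CC1)C(C)(C)O2 | intermediate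
35 | macrocyclic (7E,11Z)-dienal, 18-OH | C/C1=C/CC/C(C=O)=C\CC[C@H](CO)[C@H]2C[C@@H](CC1)C(C)(C)O2 | intermediate
36 | Meldrum's acid | CC1(C)OC(=O)CC(=O)O1 | starting material
37 | CNP0170412.1 (malonic half ester) | C/C1=C/CC/C(C=O)=C\CC[C@H](COC(=O)CC(=O)O)[C@H]2C[C@@H](CC1)C(C)(C)O2 | target

**Step count and risks**

Total steps: 24. Longest linear sequence: 23 (steps 2–24, from δ-valerolactone); 22 from (R)-limonene.

**1. Step 22 (fragmentation).**
- What may go wrong: the nine-atom bridge may hold the cyclohexane in the chair or twist form with the mesylate axial. The C12–C19 and C11–O bonds then never line up, and slower side processes (mesyl transfer, elimination) take over. The fresh enal may also be enolised and condensed by alkoxide if forcing is needed.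
- Fallback: a hydride-triggered reductive fragmentation that sets out from 31 and comes back at 34.
- LiAlH4 in THF (0 °C, then warming) adds hydride to C19 from the same open face. The aluminate alkoxide fragments on warming, and the enal is reduced at once to the macrocyclic C19 allylic alcohol F1.
- F1 is insensitive to base, so heat can be used to populate the reactive conformer. MnO2 in CH2Cl2 then re-oxidises the allylic alcohol selectively to 34.

**2. Step 18 (12-ring olefination).**
- What may go wrong: oligomerisation, sluggish addition of the fully substituted phosphonate carbanion, or erosion of E selectivity.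
- Fallback: ring-closing metathesis, setting out from 28 and rejoining at 29.
- Methylenation of the aldehyde (Ph3P=CH2, 2.2 equiv, THF, −78 °C; the first equivalent parks the phosphonate as its anion) should give the terminal-alkene keto phosphonate F2.
- Olefination of F2 with formaldehyde (aq. CH2O, K2CO3, THF), the most reactive aldehyde partner, should give the α-methylene ketone F3.
- Metathesis of F3 (second-generation Hoveyda–Grubbs catalyst, toluene, 80 °C, high dilution) joins C7 and C8 under thermodynamic control.

**3. Step 13 (desymmetrisation).**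
- What may go wrong: poor acceptance of the large lipophilic substrate by the enzyme, or hydride delivery to the other carbonyl. The latter would place the hydroxyl trans to the C13 chain and later invert the C11=C12 geometry.
- Fallback: reagent control by a small-molecule catalyst, from 21 back to 22. A Corey–Bakshi–Shibata reduction with (S)-2-methyl-oxazaborolidine (cat.) and catecholborane in toluene at −60 °C is proposed.
- The quaternary C12 acts as the large flank and fixes 11R. Hydride approach anti to the longer C13 chain selects the carbonyl that gives the cis ketol. This fallback makes no new compound (F0).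

**Further compounds**
F1 | step 22 | macrocyclic (7E,11Z)-dien-19-ol, 18-OTBS | C/C1=C/CC/C(CO)=C\CC[C@H](CO[Si](C)(C)C(C)(C)C)[C@H]2C[C@@H](CC1)C(C)(C)O2
F2 | step 18 | C8 diethyl phosphonate with C7 vinyl terminus | C[C@]1(CC[C@@H]2C[C@@H](OC2(C)C)[C@H](CCC=C)CO[Si](C)(C)C(C)(C)C)C(=O)C(P(=O)(OCC)OCC)CC[C@H]1O[Si](CC)(CC)CC
F3 | step 18 | C8 α-methylene ketone with C7 vinyl terminus | C[C@]1(CC[C@@H]2C[C@@H](OC2(C)C)[C@H](CCC=C)CO[Si](C)(C)C(C)(C)C)C(=O)C(=C)CC[C@H]1O[Si](CC)(CC)CC
F0 | step 13 | none | none
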